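**Plan**
1. Retrosynthetic cuts: C13–C14 (Stille) and C12=C13 (Stork–Zhao) in the side chain; C6–O/C5–H (hydroboration of a Δ5 alkene); the ring-B bond C9–C10; then C8–C17/C9–C11 (carboalumination/Negishi coupling) and C7–C8 (ethynylation).
2. Forward: ring A is bought as β-homocyclocitral (C1–C7, C18–C20). The C7–C12 chain is attached and epoxidised at C8–C9. Ring B is closed last by C10 attacking C9, and the diene is built at the end.
3. Enabling feature: in ring B, O-8 is equatorial and anti to the C9–C10 bond, with CH3-17, H-9 and CH3-20 axial. This is the outcome of an anti (SN2) opening at C9 of an (E)-derived C8–C9 epoxide by C10 of the tetrasubstituted C5=C10 alkene of ring A.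
4. The C5 cation left behind has β-hydrogens only on C6, so proton loss can only give the Δ5 alkene, whose α-face hydroboration gives cis H-5/O-6.
5. Stereochemistry: Sharpless kinetic-resolution epoxidation fixes C7, C8 and C9; Mitsunobu inversion turns C7 to threo. The epoxide opening carries C8 (retention) and C9 (inversion) into the ring and sets C10. Hydroboration sets C5 and C6; Stork–Zhao olefination sets 12Z.

Key step: step 5

Remark: labdane numbering (C5/C10 ring fusion, C17 on C8, C20 on C10; β = face of C20) is used for all compounds, and compound 1 is assumed to be commercial β-homocyclocitral.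

**Step 1**
Reactants: 1 2-(2,6,6-trimethylcyclohex-1-en-1-yl)acetaldehyde (β-homocyclocitral); 2 ethynylmagnesium bromide
Product: 3 rac-1-(2,6,6-trimethylcyclohex-1-en-1-yl)but-3-yn-2-ol
Conditions: THF, −78 → 0 °C; then H2O
Reagents that add atoms: none
Why: Addition of an alkynyl Grignard reagent to the aldehyde forms C7–C8; the carbinol centre is left racemic here because step 3 resolves it.

**Step 2**
Reactants: 3 rac-1-(2,6,6-trimethylcyclohex-1-en-1-yl)but-3-yn-2-ol; 4 vinyl bromide
Product: 6 rac-(3E)-3-methyl-1-(2,6,6-trimethylcyclohex-1-en-1-yl)hexa-3,5-dien-2-ol, via alkenylalane 5 (not isolated)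
Conditions: AlMe3 (3 equiv), Cp2ZrCl2 (cat.), CH2Cl2, 0 °C → rt; then 4, Pd(PPh3)4 (cat.), ZnCl2 (cat.), THF, rt; H2O work-up
Reagents that add atoms: trimethylaluminium C[Al](C)C
Why: Zr-catalysed carboalumination (Negishi) adds CH3 and Al syn across the alkyne with CH3 on the inner carbon (C8), and Pd-catalysed Negishi coupling of the alkenylalane with vinyl bromide goes with retention, so the (3E)-diene should result and no stereocentre is touched.

**Step 3**
Reactants: 6 rac-(3E)-3-methyl-1-(2,6,6-trimethylcyclohex-1-en-1-yl)hexa-3,5-dien-2-ol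
Product: 7 (1R)-1-[(2R,3R)-3-ethenyl-2-methyloxiran-2-yl]-2-(2,6,6-trimethylcyclohex-1-en-1-yl)ethan-1-ol (erythro)
Conditions: Ti(OiPr)4, D-(−)-diisopropyl tartrate, t-BuOOH (0.45 equiv), 4 Å MS, CH2Cl2, −20 °C
Reagents that add atoms: tert-butyl hydroperoxide CC(C)(C)OO
Why: Sharpless asymmetric epoxidation run as a kinetic resolution: with D-(−)-tartrate the (2R)-alcohol should react much faster and oxygen is delivered only to the allylic C8=C9 bond to give the erythro epoxy alcohol, fixing C7, C8 and C9 together; the (2S)-alcohol stays behind and is separated, and the ring and terminal alkenes, which have no allylic hydroxyl, are not epoxidised.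

**Step 4**
Reactants: 7 (1R)-1-[(2R,3R)-3-ethenyl-2-methyloxiran-2-yl]-2-(2,6,6-trimethylcyclohex-1-en-1-yl)ethan-1-ol
Product: 9 (1S)-1-[(2R,3R)-3-ethenyl-2-methyloxiran-2-yl]-2-(2,6,6-trimethylcyclohex-1-en-1-yl)ethan-1-ol (threo), via 4-nitrobenzoate 8 (not isolated)
Conditions: PPh3, DIAD, 4-O2NC6H4CO2H, toluene, 0 °C → rt; then K2CO3 (cat.), MeOH, 0 °C
Reagents that add atoms: 4-nitrobenzoic acid O=C(O)c1ccc(cc1)[N+](=O)[O-]
Why: Mitsunobu reaction: the carboxylate displaces the C7 oxyphosphonium in an SN2 step, which inverts C7 to the threo series needed for an equatorial O-7, and mild methanolysis then frees the alcohol (its oxygen now comes from the acid) without touching the epoxide.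

**Step 5**
Reactants: 9 (1S)-1-[(2R,3R)-3-ethenyl-2-methyloxiran-2-yl]-2-(2,6,6-trimethylcyclohex-1-en-1-yl)ethan-1-ol
Product: 11 7β,8α-bis(triethylsilyloxy)-13,14,15,16-tetranorlabda-5,11-diene, via diol 10 (not isolated)
Conditions: Sc(OTf)3 (10 mol %), CH2Cl2, −40 °C; then 2,6-lutidine, TESOTf, −78 → 0 °C
Reagents that add atoms: triethylsilyl trifluoromethanesulfonate CC[Si](CC)(CC)OS(=O)(=O)C(F)(F)F
Why: Proposed new method: Sc(III) held between O-7 and the oxirane oxygen (the binding mode of C3-selective openings of 2,3-epoxy alcohols) should polarize the C9–O bond, which is allylic to the vinyl group, while cleavage at C8 is disfavoured by the electron-withdrawing C7–O next to it; C10 of the tetrasubstituted C5=C10 alkene then attacks C9 anti to the leaving oxygen, and the tertiary C5 cation, whose only β-hydrogens are on C6, loses H-6 to give the Δ5 alkene and hands the proton back to O-8. The closest known reaction type is the Lewis-acid epoxide-initiated cation–olefin cyclization, together with vinyl-directed endo-selective epoxide opening by oxygen nucleophiles; new here is an alkene attacking the less substituted, allylic carbon of a trisubstituted epoxide. Ring B closes 6-endo with respect to both the epoxide and the alkene; attack at C8 would be 5-exo, and attack through C5 would give a spiro ring and is blocked by the C4 gem-dimethyl group. C9 is inverted and C8 retained, so O-8 ends anti to C9–C10 (equatorial) with CH3-17 axial and the vinyl group equatorial; this fixes the chair, the threo C7 centre then places O-7 equatorial, and the new quaternary C10 follows from the alkene geometry in that chair (C20, cis to C6, becomes axial and anti to H-9). The step needs ionization at C9 rather than C8 and capture by the alkene faster than any 1,2-shift; the vinyl group, the chelate and the six-membered transition state are meant to secure this. TESOTf then caps both hydroxyls so that O-6 can later be told apart from O-7.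

**Step 6**
Reactants: 11 7β,8α-bis(triethylsilyloxy)-13,14,15,16-tetranorlabda-5,11-diene
Product: 13 7β,8α-bis(triethylsilyloxy)-13,14,15,16-tetranorlabdane-6α,12-diol, via bis(alkylborane) 12 (not isolated)
Conditions: BH3·THF (excess), THF, 0 °C → rt; then NaOH, H2O2, 0 °C → rt
Reagents that add atoms: borane–tetrahydrofuran [BH3-][O+]1CCCC1 (boron of 12 only); hydrogen peroxide OO
Why: Hydroboration–oxidation: borane should add syn from the α-face of the Δ5 bond (β-face shielded by the axial C19 and C20 methyls; α-face also anti to the allylic 7β-silyloxy group) with boron on the less substituted C6, and on the terminal carbon of the vinyl group, and oxidation with retention gives 5α-H, 6α-OH and the primary C12 alcohol.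

**Step 7**
Reactants: 13 7β,8α-bis(triethylsilyloxy)-13,14,15,16-tetranorlabdane-6α,12-diol
Product: 14 6α-hydroxy-7β,8α-bis(triethylsilyloxy)-13,14,15,16-tetranorlabdan-12-al
Conditions: TEMPO (cat.), PhI(OAc)2, CH2Cl2, rt
Reagents that add atoms: none
Why: TEMPO/PhI(OAc)2 oxidation is selective for the primary alcohol, so the hindered secondary 6α-OH is kept for the later acetylation and no stereocentre changes.

**Step 8**
Reactants: 14 6α-hydroxy-7β,8α-bis(triethylsilyloxy)-13,14,15,16-tetranorlabdan-12-al; 15 ethyltriphenylphosphonium iodide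
Product: 16 (12Z)-13-iodo-7β,8α-bis(triethylsilyloxy)-14,15-dinorlabd-12-en-6α-ol
Conditions: 15, n-BuLi, THF, rt; I2, −78 °C; NaHMDS, −78 → −20 °C; then 14, −78 °C
Reagents that add atoms: iodine II
Why: Stork–Zhao olefination: the α-iodo ylide should react with the aldehyde under kinetic control to give the (Z)-2-iodoalkene (iodine cis to C11), which fixes the later 12Z geometry.

**Step 9**
Reactants: 16 (12Z)-13-iodo-7β,8α-bis(triethylsilyloxy)-14,15-dinorlabd-12-en-6α-ol; 17 tributyl(vinyl)stannane
Product: 18 (12Z)-7β,8α-bis(triethylsilyloxy)labda-12,14-dien-6α-ol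
Conditions: Pd2(dba)3 (cat.), AsPh3, CuI (cat.), DMF, rt
Reagents that add atoms: none
Why: Stille coupling of the alkenyl iodide with the vinylstannane goes with retention of double-bond geometry and tolerates the free hydroxyl and the silyl ethers, giving the (12Z)-diene.

**Step 10**
Reactants: 18 (12Z)-7β,8α-bis(triethylsilyloxy)labda-12,14-dien-6α-ol
Product: 19 (12Z)-6α-acetoxy-7β,8α-bis(triethylsilyloxy)labda-12,14-diene
Conditions: Ac2O, DMAP, Et3N, CH2Cl2, rt → 40 °C
Reagents that add atoms: acetic anhydride CC(=O)OC(C)=O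
Why: DMAP-catalysed acylation: O-6 is the only free hydroxyl (O-7 and O-8 are silylated), so the acetate goes on the right oxygen.

**Step 11**
Reactants: 19 (12Z)-6α-acetoxy-7β,8α-bis(triethylsilyloxy)labda-12,14-diene
Product: 20 (12Z)-6α-acetoxylabda-12,14-diene-7β,8α-diol (target)
Conditions: HF·pyridine, pyridine, THF, 0 °C → rt
Reagents that add atoms: none
Why: Fluoride-mediated desilylation under buffered, weakly acidic conditions should remove both triethylsilyl ethers without acetyl migration or acid-induced cyclization of the 8-hydroxy diene.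

**Compound list**
1 | 2-(2,6,6-trimethylcyclohex-1-en-1-yl)acetaldehyde (β-homocyclocitral) | CC1=C(CC=O)C(C)(C)CCC1 | starting material
2 | ethynylmagnesium bromide | C#C[Mg]Br | starting material
3 | rac-1-(2,6,6-trimethylcyclohex-1-en-1-yl)but-3-yn-2-ol | CC1=C(CC(O)C#C)C(C)(C)CCC1 | intermediate
4 | vinyl bromide | C=CBr | starting material
5 | [(1E)-3-(dimethylalumanyloxy)-2-methyl-4-(2,6,6-trimethylcyclohex-1-en-1-yl)but-1-en-1-yl]dimethylalumane (not isolated) | CC1=C(CC(O[Al](C)C)/C(C)=C/[Al](C)C)C(C)(C)CCC1 | intermediate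
6 | rac-(3E)-3-methyl-1-(2,6,6-trimethylcyclohex-1-en-1-yl)hexa-3,5-dien-2-ol | CC1=C(CC(O)/C(C)=C/C=C)C(C)(C)CCC1 | intermediate
7 | (1R)-1-[(2R,3R)-3-ethenyl-2-methyloxiran-2-yl]-2-(2,6,6-trimethylcyclohex-1-en-1-yl)ethan-1-ol (erythro) | C=C[C@H]1O[C@]1(C)[C@H](O)CC1=C(C)CCCC1(C)C | intermediate
8 | (1S)-1-[(2R,3R)-3-ethenyl-2-methyloxiran-2-yl]-2-(2,6,6-trimethylcyclohex-1-en-1-yl)ethyl 4-nitrobenzoate (not isolated) | C=C[C@H]1O[C@]1(C)[C@@H](OC(=O)c1ccc(cc1)[N+](=O)[O-])CC1=C(C)CCCC1(C)C | intermediate
9 | (1S)-1-[(2R,3R)-3-ethenyl-2-methyloxiran-2-yl]-2-(2,6,6-trimethylcyclohex-1-en-1-yl)ethan-1-ol (threo) | C=C[C@H]1O[C@]1(C)[C@@H](O)CC1=C(C)CCCC1(C)C | intermediate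
10 | 13,14,15,16-tetranorlabda-5,11-diene-7β,8α-diol (not isolated) | C=C[C@H]1[C@](C)(O)[C@@H](O)C=C2C(C)(C)CCC[C@@]21C | intermediate
11 | 7β,8α-bis(triethylsilyloxy)-13,14,15,16-tetranorlabda-5,11-diene | C=C[C@H]1[C@](C)(O[Si](CC)(CC)CC)[C@@H](O[Si](CC)(CC)CC)C=C2C(C)(C)CCC[C@@]21C | intermediate
12 | 6α,12-bis(boranyl)-7β,8α-bis(triethylsilyloxy)-13,14,15,16-tetranorlabdane, 5α-H (not isolated) | [BH2]CC[C@H]1[C@](C)(O[Si](CC)(CC)CC)[C@@H](O[Si](CC)(CC)CC)[C@H]([BH2])[C@H]2C(C)(C)CCC[C@@]21C | intermediate
13 | 7β,8α-bis(triethylsilyloxy)-13,14,15,16-tetranorlabdane-6α,12-diol | OCC[C@H]1[C@](C)(O[Si](CC)(CC)CC)[C@@H](O[Si](CC)(CC)CC)[C@H](O)[C@H]2C(C)(C)CCC[C@@]21C | intermediate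
14 | 6α-hydroxy-7β,8α-bis(triethylsilyloxy)-13,14,15,16-tetranorlabdan-12-al | O=CC[C@H]1[C@](C)(O[Si](CC)(CC)CC)[C@@H](O[Si](CC)(CC)CC)[C@H](O)[C@H]2C(C)(C)CCC[C@@]21C | intermediate
15 | ethyltriphenylphosphonium iodide | CC[P+](c1ccccc1)(c1ccccc1)c1ccccc1.[I-] | starting material
16 | (12Z)-13-iodo-7β,8α-bis(triethylsilyloxy)-14,15-dinorlabd-12-en-6α-ol | I/C(C)=C\C[C@H]1[C@](C)(O[Si](CC)(CC)CC)[C@@H](O[Si](CC)(CC)CC)[C@H](O)[C@H]2C(C)(C)CCC[C@@]21C | intermediate
17 | tributyl(vinyl)stannane | C=C[Sn](CCCC)(CCCC)CCCC | starting material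
18 | (12Z)-7β,8α-bis(triethylsilyloxy)labda-12,14-dien-6α-ol | C=C/C(C)=C\C[C@H]1[C@](C)(O[Si](CC)(CC)CC)[C@@H](O[Si](CC)(CC)CC)[C@H](O)[C@H]2C(C)(C)CCC[C@@]21C | intermediate
19 | (12Z)-6α-acetoxy-7β,8α-bis(triethylsilyloxy)labda-12,14-diene | C=C/C(C)=C\C[C@H]1[C@](C)(O[Si](CC)(CC)CC)[C@@H](O[Si](CC)(CC)CC)[C@H](OC(C)=O)[C@H]2C(C)(C)CCC[C@@]21C | intermediate
20 | (12Z)-6α-acetoxylabda-12,14-diene-7β,8α-diol, (5S,6R,7S,8S,9R,10S) | C=C/C(C)=C\C[C@H]1[C@](C)(O)[C@@H](O)[C@H](OC(C)=O)[C@H]2C(C)(C)CCC[C@@]21C | target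

Total step count: 11. Longest linear sequence: 11 steps (from 1).

**Steps most likely to fail**

Step 5 (proposed new method). The Lewis acid may instead trigger ionization at the tertiary C8 with a 1,2-hydride or alkyl shift (epoxide-to-carbonyl rearrangement). The C5 cation may be captured by O-8 or undergo a methyl shift, or C9 may lose its configuration through a free allyl cation. The fallback sets out from 9, uses an allylic-cation-initiated cation–olefin cyclization and returns at 11. Pd(PPh3)4-catalysed 1,4-addition of acetic acid to the vinyl epoxide gives (2E,4S,5S)-4,5-dihydroxy-4-methyl-6-(2,6,6-trimethylcyclohex-1-en-1-yl)hex-2-en-1-yl acetate F1. TESOTf/2,6-lutidine gives its bis(triethylsilyl) ether F2. SnCl4 in CH2Cl2 at −78 °C ionizes the allylic acetate, C10 of the ring alkene captures the allyl cation at C9 in a chair with both silyloxy groups and the vinyl group equatorial, and loss of H-6 gives 11.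

Step 4. The SN2 displacement at C7, next to the fully substituted oxirane carbon, may be slow, so that elimination or opening of the epoxide by the acid takes over. The fallback sets out from 7 and returns at 9 by oxidation and reagent-controlled reduction instead of substitution. Dess–Martin periodinane gives 1-[(2S,3R)-3-ethenyl-2-methyloxiran-2-yl]-2-(2,6,6-trimethylcyclohex-1-en-1-yl)ethan-1-one F3. Corey–Bakshi–Shibata reduction with the (R)-methyl oxazaborolidine and catecholborane at −78 °C should then deliver the (1S)-alcohol 9.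

Step 6. Borane addition to the hindered trisubstituted Δ5 bond may be slow or poorly face-selective. The fallback sets out from 11 and returns at 13, replacing hydroboration of the ring alkene by epoxidation and Ti(III) reductive opening. 9-BBN followed by NaOH/H2O2 converts only the vinyl group, giving 7β,8α-bis(triethylsilyloxy)-13,14,15,16-tetranorlabd-5-en-12-ol F4. mCPBA/NaHCO3 epoxidises the Δ5 bond from the open α-face to 5α,6α-epoxy-7β,8α-bis(triethylsilyloxy)-13,14,15,16-tetranorlabdan-12-ol F5. Cp2TiCl (from Cp2TiCl2 and Mn) with 1,4-cyclohexadiene in THF opens the epoxide homolytically to the tertiary C5 radical with oxygen kept on C6, and hydrogen-atom transfer from the α-face gives 13.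

**Further compounds**
F1 | step 5 | (2E,4S,5S)-4,5-dihydroxy-4-methyl-6-(2,6,6-trimethylcyclohex-1-en-1-yl)hex-2-en-1-yl acetate | CC(=O)OC/C=C/[C@](C)(O)[C@@H](O)CC1=C(C)CCCC1(C)C
F2 | step 5 | (2E,4S,5S)-4-methyl-4,5-bis(triethylsilyloxy)-6-(2,6,6-trimethylcyclohex-1-en-1-yl)hex-2-en-1-yl acetate | CC(=O)OC/C=C/[C@](C)(O[Si](CC)(CC)CC)[C@@H](O[Si](CC)(CC)CC)CC1=C(C)CCCC1(C)C
F3 | step 4 | 1-[(2S,3R)-3-ethenyl-2-methyloxiran-2-yl]-2-(2,6,6-trimethylcyclohex-1-en-1-yl)ethan-1-one | C=C[C@H]1O[C@]1(C)C(=O)CC1=C(C)CCCC1(C)C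
F4 | step 6 | 7β,8α-bis(triethylsilyloxy)-13,14,15,16-tetranorlabd-5-en-12-ol | OCC[C@H]1[C@](C)(O[Si](CC)(CC)CC)[C@@H](O[Si](CC)(CC)CC)C=C2C(C)(C)CCC[C@@]21C
F5 | step 6 | 5α,6α-epoxy-7β,8α-bis(triethylsilyloxy)-13,14,15,16-tetranorlabdan-12-ol | OCC[C@H]1[C@](C)(O[Si](CC)(CC)CC)[C@@H](O[Si](CC)(CC)CC)[C@@H]2O[C@@]23C(C)(C)CCC[C@@]31C
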